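Retrosynthetic cuts, in order: the C3–O angelate ester, the C11–O aryl ether, the C9–C11 bond (back to a C9 ketone), re-addition of a C6 oxygen, and last the two ring A bonds C1–C10 and C4–C5.
Enabling feature: ring B (C5–C10) carries methyl groups on C8 and C10, the C7=C8 alkene and a one-carbon branch on C9. This is the pattern of 2,6-dimethyl-1,4-benzoquinone, while C1–C4 with the C2 oxygen and the C4 gem-dimethyl group are the chain of mesityl oxide.
Forward: ring B is bought as the quinone, and ring A is closed on it in one catalytic enantioselective [4+2] step with the 2-silyloxydiene from mesityl oxide. The C2 enol silane formed there masks the ketone and marks C3 up to step 9.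
The C6 oxygen leaves through the only enol triflate the adduct can form (C5=C6), and Li/NH3 reduction of the resulting 5,7-dien-9-one places H5 trans to the C10 methyl. Methylenation and hydroboration add C11; Mitsunobu etherification, C3 oxidation, equilibration and angeloylation finish the route.
Stereochemistry: C10 comes from the chiral catalyst. C5 (axial protonation), C9 (hydroboration opposite the axial methyl) and C3 (equilibration to the equatorial ketol) are all relayed from C10.
Key step: step 2

Numbering: drimane numbering is used for all bicyclic compounds (decalin C1–C10, C11 on C9, methyl groups on C4 twice, C8 and C10). Compounds that lack C11 are named as 11-nordrimanes.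
Assumption: the accepted binding model (boron on the C6 oxygen lone pair syn to C5–H, a C5–H···O contact, one quinone face covered by a catalyst aryl group) points to the (S)-configured precatalyst for (10R)-5; the (R)-antipode is equally available should the sense be opposite.

Step 1
Reactants: 1 mesityl oxide (4-methylpent-3-en-2-one)
Product: 3 4-methyl-2-(triisopropylsilyloxy)penta-1,3-diene, via lithium dienolate 2 (not isolated)
Conditions: LiN(i-Pr)2, THF, −78 °C; TIPSOTf, −78 → 0 °C
Reagents that add atoms: triisopropylsilyl trifluoromethanesulfonate, CC(C)[Si](C(C)C)(C(C)C)OS(=O)(=O)C(F)(F)F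
Why: Kinetic enolate formation and O-silylation: the hindered amide removes an α′ proton of the acetyl methyl group at −78 °C faster than a γ proton, and the hard silyl triflate traps the cross-conjugated enolate 2 on oxygen, which gives the 2-silyloxydiene and not the linear dienol ether; no stereocentre is formed.

Step 2
Reactants: 3 4-methyl-2-(triisopropylsilyloxy)penta-1,3-diene; 4 2,6-dimethyl-1,4-benzoquinone
Product: 5 cis-fused (5S,10R)-2-(triisopropylsilyloxy)-11-nordrima-2,7-diene-6,9-dione
Conditions: 3 (1.5 equiv), (S)-1-(2-methylphenyl)-3,3-diphenyltetrahydro-1H,3H-pyrrolo[1,2-c][1,3,2]oxazaborole (20 mol %), HNTf2 (18 mol %), CH2Cl2, −78 → −40 °C; Et3N quench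
Reagents that add atoms: none
Why: Proposed new method: the N-protonated oxazaborolidine binds the C6 carbonyl oxygen, the only one flanked by C–H groups (C5–H can hydrogen-bond to the catalyst oxygen, whereas the C9 oxygen is walled in by two methyl groups), so methyl-bearing C10 becomes the electrophilic β-carbon, the nucleophilic CH2 terminus of 3 (C1) bonds to it first and C4 then bonds to C5. The event is a strongly asynchronous [4+2] cycloaddition whose stepwise limit is a Mukaiyama–Michael addition followed by Michael closure; the closest known reaction types are the oxazaborolidinium-catalysed Diels–Alder additions of 2-silyloxybutadienes to alkylated benzoquinones and the strong-acid-catalysed additions of 4,4-disubstituted 2-silyloxydienes to hindered enones, and only the pairing of the chiral catalyst with a 4,4-dimethyl diene terminus is without precedent. Ring A closes as a six-membered ring, either in one suprafacial [4π+2π] event or, at the stepwise limit, by 6-(enolexo)-endo-trig attack of the boron enolate carbon C5 on C4 of the silyloxyallyl cation, and it emerges as the C2=C3 enol silane. C10 is fixed by the catalyst, which by covering one face of the bound quinone chooses between the two enantiotopic faces of the reacting C=C bond, and C5 follows from delivery of C4 to the same face, which gives the cis fusion. The step needs regioselectivity (C1 to C10), secured by the match of the C2 oxygen donor with the C6-bound acid, and mono-addition, secured because the remaining C7=C8 bond sits in a much less electrophilic and more hindered ene-dione. The gem-dimethyl terminus disfavours the s-cis diene, which is why the bulky, slowly migrating TIPS group, triflimide activation and an excess of 3 are chosen, since they keep the cationic terminus available long enough to close.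

Step 3
Reactants: 5 cis-fused (5S,10R)-2-(triisopropylsilyloxy)-11-nordrima-2,7-diene-6,9-dione
Product: 7 (10R)-2-(triisopropylsilyloxy)-6-(trifluoromethylsulfonyloxy)-11-nordrima-2,5,7-trien-9-one, via potassium enolate 6 (not isolated)
Conditions: KN(SiMe3)2, THF, −78 °C; PhNTf2, −78 → 0 °C
Reagents that add atoms: N-phenylbis(trifluoromethanesulfonimide), O=S(=O)(N(c1ccccc1)S(=O)(=O)C(F)(F)F)C(F)(F)F
Why: Kinetic enolate triflation: C9 has no α-hydrogen, so only the C6 carbonyl can enolise, and the amide base at −78 °C takes the α′ proton H5 rather than a γ proton of the C8 methyl group, which tells the two carbonyl groups apart without protection and deliberately erases the cis C5 centre, whose base equilibration is not relied on because the flattened ene-dione ring tolerates the cis fusion too well.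

Step 4
Reactants: 7 (10R)-2-(triisopropylsilyloxy)-6-(trifluoromethylsulfonyloxy)-11-nordrima-2,5,7-trien-9-one
Product: 8 (10R)-2-(triisopropylsilyloxy)-11-nordrima-2,5,7-trien-9-one
Conditions: Pd(OAc)2 (5 mol %), PPh3 (10 mol %), HCO2H, Et3N, DMF, 60 °C, dark
Reagents that add atoms: none
Why: Palladium-catalysed formate hydrogenolysis of a vinyl triflate: oxidative addition to zerovalent palladium formed in the flask, exchange of triflate for formate, loss of CO2 and C–H reductive elimination replace C6–O by C6–H in an amine-buffered medium that spares the enol silane, and the product, a fully blocked 6,6-dialkylcyclohexa-2,4-dienone, can neither tautomerise to a phenol nor readily dimerise.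

Step 5
Reactants: 8 (10R)-2-(triisopropylsilyloxy)-11-nordrima-2,5,7-trien-9-one
Product: 11 trans-fused (5R,10R)-2-(triisopropylsilyloxy)-11-nordrima-2,7-dien-9-one, via lithium dienolate 9 (not isolated), via deconjugated enone 10 (not isolated)
Conditions: Li, NH3–THF, t-BuOH (1 equiv), −78 °C; solid NH4Cl; crude product, 1,8-diazabicyclo[5.4.0]undec-7-ene (cat.), CH2Cl2, rt
Reagents that add atoms: none
Why: Dissolving-metal (Birch-type) 1,6-reduction of a linear dienone: two electrons and one proton convert 8 into the extended enolate 9, the proton entering at the δ-carbon C5 along the axis that keeps overlap with the π system and on the face opposite the C10 methyl (the other face is flanked by the C10 and C4 methyl groups), which sets the trans ring fusion (5R) for good because C5 is no longer next to a carbonyl, after which α-protonation gives 10 and the amidine base moves the alkene into conjugation as the C7=C8 enone.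

Step 6
Reactants: 11 trans-fused (5R,10R)-2-(triisopropylsilyloxy)-11-nordrima-2,7-dien-9-one
Product: 12 (5R,10R)-2-(triisopropylsilyloxy)drima-2,7,9(11)-triene
Conditions: Cp2TiMe2, toluene, 75 °C, dark
Reagents that add atoms: dimethyltitanocene, C[Ti](C)(C1C=CC=C1)C1C=CC=C1
Why: Petasis olefination: Cp2Ti=CH2, released thermally from Cp2TiMe2, is small and non-basic, so that the hindered and γ-enolisable C9 ketone should be methylenated through an oxatitanacyclobutane without dienolate formation, while C2, still an enol silane, cannot compete.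

Step 7
Reactants: 12 (5R,10R)-2-(triisopropylsilyloxy)drima-2,7,9(11)-triene
Product: 14 (5R,9R,10R)-2-(triisopropylsilyloxy)drima-2,7-dien-11-ol, via alkylborane 13 (not isolated)
Conditions: 9-borabicyclo[3.3.1]nonane (9-BBN), THF, rt → 50 °C; 30% H2O2, aq NaOH, 0 °C
Reagents that add atoms: hydrogen peroxide, OO
Why: Hydroboration–oxidation: the bulky borane places boron on the unhindered terminus C11 of the 1,1-disubstituted alkene and ignores the trisubstituted C7=C8 and C2=C3 bonds, hydrogen reaches C9 on the face opposite the axial C10 methyl group, so that C11 ends up equatorial and cis to that methyl (9R), and oxidation keeps the configuration.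

Step 8
Reactants: 14 (5R,9R,10R)-2-(triisopropylsilyloxy)drima-2,7-dien-11-ol; 15 umbelliferone (7-hydroxycoumarin)
Product: 16 7-{[(5R,9R,10R)-2-(triisopropylsilyloxy)drima-2,7-dien-11-yl]oxy}coumarin
Conditions: PPh3, diisopropyl azodicarboxylate (DIAD), THF, 0 °C → rt
Reagents that add atoms: none
Why: Mitsunobu etherification: the acidic 7-hydroxyl of 15 protonates the betaine and its phenoxide displaces the oxyphosphonium group at primary C11, so that no stereocentre is touched and the neutral medium spares the enol silane and the lactone.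

Step 9
Reactants: 16 7-{[(5R,9R,10R)-2-(triisopropylsilyloxy)drima-2,7-dien-11-yl]oxy}coumarin
Product: 18 7-{[(3R,5S,9R,10R)-3-hydroxy-2-oxodrim-7-en-11-yl]oxy}coumarin, via silyloxy epoxide 17 (not isolated)
Conditions: dimethyldioxirane (1.0 equiv), acetone–CH2Cl2, −78 → −40 °C; Et3N·3HF, 0 °C
Reagents that add atoms: dimethyldioxirane, CC1(C)OO1
Why: Rubottom oxidation: the electron-rich C2=C3 enol silane should be epoxidised by the electrophilic dioxirane much faster than the trisubstituted C7=C8 alkene or the electron-poor coumarin, attack comes from the face opposite the axial C10 and C4 methyl groups, and fluoride collapses 17 to the ketol with retention at C3, so that the oxygen is on the right carbon but axial (3R) and is corrected in step 10.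

Step 10
Reactants: 18 7-{[(3R,5S,9R,10R)-3-hydroxy-2-oxodrim-7-en-11-yl]oxy}coumarin
Product: 19 7-{[(3S,5S,9R,10R)-3-hydroxy-2-oxodrim-7-en-11-yl]oxy}coumarin
Conditions: 1,8-diazabicyclo[5.4.0]undec-7-ene (0.3 equiv), degassed toluene, argon, 60 °C
Reagents that add atoms: none
Why: Base-catalysed ketol epimerisation through the enediolate, the reaction type known from the axial-to-equatorial equilibration of steroidal ring A ketols and their acetates: the equatorial 3S alcohol, hydrogen-bonded to the C2 carbonyl and free of the syn-axial contacts with H1 and H5, should be the sink, and the transposed 2-hydroxy-3-ketone should stay unpopulated because it would put an sp3 C2–H under both axial methyl groups.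

Step 11
Reactants: 19 7-{[(3S,5S,9R,10R)-3-hydroxy-2-oxodrim-7-en-11-yl]oxy}coumarin; 20 angelic acid ((Z)-2-methylbut-2-enoic acid)
Product: 22 7-{[(3S,5S,9R,10R)-3-angeloyloxy-2-oxodrim-7-en-11-yl]oxy}coumarin (CNP0111364.1), via mixed anhydride 21 (not isolated)
Conditions: 20, 2,4,6-trichlorobenzoyl chloride, Et3N, toluene, rt; then 19, 80 °C
Reagents that add atoms: none
Why: Yamaguchi-type mixed-anhydride esterification run without a nucleophilic pyridine catalyst, the variant established for angelates: the alcohol attacks the less hindered angeloyl carbonyl of 21, no conjugate addition–elimination channel is open so that the Z geometry is kept, and C3 stays in its thermodynamic equatorial configuration.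

Compound list
1 | mesityl oxide (4-methylpent-3-en-2-one) | CC(=O)C=C(C)C | starting material
2 | lithium 4-methylpenta-1,3-dien-2-olate | [Li+].[O-]C(=C)C=C(C)C | intermediate
3 | 4-methyl-2-(triisopropylsilyloxy)penta-1,3-diene | C=C(O[Si](C(C)C)(C(C)C)C(C)C)C=C(C)C | intermediate
4 | 2,6-dimethyl-1,4-benzoquinone | CC1=CC(=O)C=C(C)C1=O | starting material
5 | (5S,10R)-2-(triisopropylsilyloxy)-11-nordrima-2,7-diene-6,9-dione, cis-fused (H5 and the C10 methyl on the same face) | C1(O[Si](C(C)C)(C(C)C)C(C)C)=CC(C)(C)[C@@H]2C(=O)C=C(C)C(=O)[C@]2(C)C1 | intermediate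
6 | potassium C5=C6 enolate of 5 | C1(O[Si](C(C)C)(C(C)C)C(C)C)=CC(C)(C)C2=C([O-])C=C(C)C(=O)[C@]2(C)C1.[K+] | intermediate
7 | (10R)-2-(triisopropylsilyloxy)-6-(trifluoromethylsulfonyloxy)-11-nordrima-2,5,7-trien-9-one | C1(O[Si](C(C)C)(C(C)C)C(C)C)=CC(C)(C)C2=C(OS(=O)(=O)C(F)(F)F)C=C(C)C(=O)[C@]2(C)C1 | intermediate
8 | (10R)-2-(triisopropylsilyloxy)-11-nordrima-2,5,7-trien-9-one | C1(O[Si](C(C)C)(C(C)C)C(C)C)=CC(C)(C)C2=CC=C(C)C(=O)[C@]2(C)C1 | intermediate
9 | lithium (5R,10R)-2-(triisopropylsilyloxy)-11-nordrima-2,6,8-trien-9-olate, trans-fused | C1(O[Si](C(C)C)(C(C)C)C(C)C)=CC(C)(C)[C@H]2C=CC(C)=C([O-])[C@]2(C)C1.[Li+] | intermediate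
10 | (5R,10R)-2-(triisopropylsilyloxy)-11-nordrima-2,6-dien-9-one, trans-fused, either C8 epimer | C1(O[Si](C(C)C)(C(C)C)C(C)C)=CC(C)(C)[C@H]2C=CC(C)C(=O)[C@]2(C)C1 | intermediate
11 | (5R,10R)-2-(triisopropylsilyloxy)-11-nordrima-2,7-dien-9-one, trans-fused (H5 opposite the C10 methyl) | C1(O[Si](C(C)C)(C(C)C)C(C)C)=CC(C)(C)[C@H]2CC=C(C)C(=O)[C@]2(C)C1 | intermediate
12 | (5R,10R)-2-(triisopropylsilyloxy)drima-2,7,9(11)-triene | C1(O[Si](C(C)C)(C(C)C)C(C)C)=CC(C)(C)[C@H]2CC=C(C)C(=C)[C@]2(C)C1 | intermediate
13 | B-[2-(triisopropylsilyloxy)drima-2,7-dien-11-yl]-9-borabicyclo[3.3.1]nonane, configured as 14 | C1(O[Si](C(C)C)(C(C)C)C(C)C)=CC(C)(C)[C@H]2CC=C(C)[C@@H](CB3C4CCCC3CCC4)[C@]2(C)C1 | intermediate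
14 | (5R,9R,10R)-2-(triisopropylsilyloxy)drima-2,7-dien-11-ol (C11 equatorial, cis to the C10 methyl) | C1(O[Si](C(C)C)(C(C)C)C(C)C)=CC(C)(C)[C@H]2CC=C(C)[C@@H](CO)[C@]2(C)C1 | intermediate
15 | umbelliferone (7-hydroxycoumarin) | Oc1ccc2ccc(=O)oc2c1 | starting material
16 | 7-{[(5R,9R,10R)-2-(triisopropylsilyloxy)drima-2,7-dien-11-yl]oxy}coumarin | C1(O[Si](C(C)C)(C(C)C)C(C)C)=CC(C)(C)[C@H]2CC=C(C)[C@@H](COc3ccc4ccc(=O)oc4c3)[C@]2(C)C1 | intermediate
17 | 7-{[(2R,3R,5S,9R,10R)-2,3-epoxy-2-(triisopropylsilyloxy)drim-7-en-11-yl]oxy}coumarin (epoxide opposite the C10 methyl) | O1[C@@H]2C(C)(C)[C@H]3CC=C(C)[C@@H](COc4ccc5ccc(=O)oc5c4)[C@]3(C)C[C@]12O[Si](C(C)C)(C(C)C)C(C)C | intermediate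
18 | 7-{[(3R,5S,9R,10R)-3-hydroxy-2-oxodrim-7-en-11-yl]oxy}coumarin (3-OH axial, opposite the C10 methyl) | O[C@H]1C(=O)C[C@@]2(C)[C@H](COc3ccc4ccc(=O)oc4c3)C(C)=CC[C@@H]2C1(C)C | intermediate
19 | 7-{[(3S,5S,9R,10R)-3-hydroxy-2-oxodrim-7-en-11-yl]oxy}coumarin (3-OH equatorial, cis to the C10 methyl) | O[C@@H]1C(=O)C[C@@]2(C)[C@H](COc3ccc4ccc(=O)oc4c3)C(C)=CC[C@@H]2C1(C)C | intermediate
20 | angelic acid ((Z)-2-methylbut-2-enoic acid) | C/C=C(/C)C(=O)O | starting material
21 | angelic 2,4,6-trichlorobenzoic anhydride | C/C=C(/C)C(=O)OC(=O)c1c(Cl)cc(Cl)cc1Cl | intermediate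
22 | 7-{[(3S,5S,9R,10R)-3-angeloyloxy-2-oxodrim-7-en-11-yl]oxy}coumarin, CNP0111364.1 | C/C=C(/C)C(=O)O[C@@H]1C(=O)C[C@@]2(C)[C@H](COc3ccc4ccc(=O)oc4c3)C(C)=CC[C@@H]2C1(C)C | target

Total step count: 11. Longest linear sequence: 11 steps (1 to 22); 4, 15 and 20 enter as purchased.

Steps most likely to fail

**Step 2.**
- Risk: the gem-dimethyl terminus may keep the diene out of the s-cis geometry. Silyl transfer would then outrun closure of the C4–C5 bond, or facial control by the catalyst would erode.
- The fallback uses known chemistry and sets out from 3 and 4. The two bonds are made one after the other under achiral catalysis, a sequence known for hindered 2-silyloxydienes and β-substituted enones.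
- Catalytic HNTf2 in CH2Cl2 at −78 °C should stop after C1–C10 bond formation and silyl transfer. This gives racemic 2,6-dimethyl-6-(4-methyl-2-oxopent-3-en-1-yl)-4-(triisopropylsilyloxy)cyclohexa-2,4-dien-1-one F1.
- Warming with more HNTf2 (or AlBr3/AlMe3) lets the silyl dienol ether carbon C5 add to C4 of the pendant enone. This is an intramolecular Mukaiyama–Michael addition in which silicon passes to the C2 oxygen.
- The closure gives 5 together with its mirror image, the (5R,10S)-adduct F2.
- Preparative chromatography on a chiral stationary phase separates the two, and the route is rejoined at 5.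

**Step 5.**
- Risk: the radical anion may be protonated at C7 instead of the hindered C5 (1,4- in place of 1,6-reduction), or the facial selectivity at C5 may be poor.
- The fallback replaces kinetic protonation by thermodynamic control in a ring B that is no longer flat. It sets out from 5 and thereby also bypasses steps 3 and 4.
- Zn in AcOH–THF at 0 °C reduces the ene-dione to the cis-fused saturated 6,9-dione F3.
- 1,8-Diazabicyclo[5.4.0]undec-7-ene in toluene equilibrates C5 and C8 to the trans-fused dione with equatorial C8 methyl F4. This isomer should be the sink because, with C7 and C8 sp3, the cis-fused chair that tucks a C4 methyl under ring B meets a syn-axial C7–H.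
- KN(SiMe3)2 then PhNTf2 at −78 °C takes the least hindered α-protons (C7) and gives the C6=C7 enol triflate F5.
- Pd(OAc)2/PPh3/HCO2H/Et3N hydrogenolysis gives 10, where the route is rejoined for the amidine-catalysed conjugation to 11.

**Step 9.**
- Risk: epoxidation of the C7=C8 alkene may compete with oxidation of the hindered enol silane.
- The fallback replaces alkene epoxidation by a polar acetoxylation that only a nucleophilic enol silane can undergo. It sets out from 16.
- Pb(OAc)4 in CH2Cl2 at 0 °C gives the 3-acetoxy-2-ketone F6, through a lead enolate and acetate transfer, with C3 configuration left open.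
- K2CO3 in MeOH at rt removes the acetate and at the same time equilibrates the ketol to the equatorial isomer. The route is rejoined at 19, and step 10 is absorbed.

Further compounds
F1 | step 2 | racemic 2,6-dimethyl-6-(4-methyl-2-oxopent-3-en-1-yl)-4-(triisopropylsilyloxy)cyclohexa-2,4-dien-1-one | CC1=CC(O[Si](C(C)C)(C(C)C)C(C)C)=CC(C)(CC(=O)C=C(C)C)C1=O
F2 | step 2 | (5R,10S)-2-(triisopropylsilyloxy)-11-nordrima-2,7-diene-6,9-dione, mirror image of 5 | C1(O[Si](C(C)C)(C(C)C)C(C)C)=CC(C)(C)[C@H]2C(=O)C=C(C)C(=O)[C@@]2(C)C1
F3 | step 5 | cis-fused (5S,10R)-2-(triisopropylsilyloxy)-11-nordrim-2-ene-6,9-dione, either C8 epimer | C1(O[Si](C(C)C)(C(C)C)C(C)C)=CC(C)(C)[C@@H]2C(=O)CC(C)C(=O)[C@]2(C)C1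
F4 | step 5 | trans-fused (5R,8S,10R)-2-(triisopropylsilyloxy)-11-nordrim-2-ene-6,9-dione | C1(O[Si](C(C)C)(C(C)C)C(C)C)=CC(C)(C)[C@H]2C(=O)C[C@H](C)C(=O)[C@]2(C)C1
F5 | step 5 | (5R,8S,10R)-2-(triisopropylsilyloxy)-6-(trifluoromethylsulfonyloxy)-11-nordrima-2,6-dien-9-one | C1(O[Si](C(C)C)(C(C)C)C(C)C)=CC(C)(C)[C@H]2C(OS(=O)(=O)C(F)(F)F)=C[C@H](C)C(=O)[C@]2(C)C1
F6 | step 9 | 7-{[(5S,9R,10R)-3-acetoxy-2-oxodrim-7-en-11-yl]oxy}coumarin, either C3 epimer | CC(=O)OC1C(=O)C[C@@]2(C)[C@H](COc3ccc4ccc(=O)oc4c3)C(C)=CC[C@@H]2C1(C)C
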